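Incarvillateine is cut at its two ester bonds into α-truxillic acid (the solid-state photodimer of a ferulic acid derivative) and two copies of a bicyclic amino ketone. In that ketone the C4–C4a unit shared by the piperidine and cyclopentanone rings lies between C3 (on N2) and C5 (α to C6=O), so both rings are traced to one [2+2] photocycloaddition/retro-Mannich fragmentation: a propenyl group is inserted into the C3=C5 bond of a seven-membered vinylogous amide, forming C4a–C5, C3–C4 and the cis ring fusion in one operation. The precursor, (5S,6R)-1,5-dimethyl-6-[(E)-propenyl]tetrahydroazepin-4-one, holds every skeletal atom; its stereocentres come from an Ireland–Claisen rearrangement.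

Key step: step 9

Remark on numbering: the alkaloid atoms keep the cyclopenta[c]pyridine numbers (C1, N2, C3, C4, C4a, C5, C6, C7, C7a) in all intermediates.
Assumption: borohydride reduction of ketone 25 is taken to occur from the convex face and to give the 6S alcohol, so both ester bonds are made with inversion (Mitsunobu) and not by acylation.
Remark on the precursor: nitrogen is carried as a Boc carbamate up to the ynone, because hydrogenolysis of a benzyl group is excluded by the alkene and a free γ-amino amide would lactamise; the C5 methyl group is placed cis to the propenyl group, which is already the C7 configuration of the alkaloid.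

Step 1
Reactants: 1 (S)-but-3-yn-2-ol; 2 N-methylbenzylamine
Product: 4 (2S)-5-[benzyl(methyl)amino]pent-3-yn-2-ol, via iminium ion 3 (not isolated)
Conditions: (CH2O)n, CuBr (cat.), dioxane, 80 °C
Reagents that add atoms: formaldehyde (as paraformaldehyde), C=O
Why: Alkyne Mannich reaction (three-component aminomethylation): the terminal alkyne, activated by CuBr, adds to iminium ion 3 formed from formaldehyde and the secondary amine; the free propargylic alcohol is tolerated and its stereocentre is not involved.

Step 2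
Reactants: 4 (2S)-5-[benzyl(methyl)amino]pent-3-yn-2-ol
Product: 6 (2S,3E)-5-[benzyl(methyl)amino]pent-3-en-2-ol, via alkenylaluminate 5 (not isolated)
Conditions: LiAlH4, THF, 0 °C to 45 °C; then aq. NaOH
Reagents that add atoms: none
Why: Hydride reduction of a propargylic alcohol: the alkoxyaluminium hydride delivers hydride to the proximal alkyne carbon to give cyclic alkenylaluminate 5, and protonolysis of its C–Al bond with retention gives only the (E)-alkene, the carbinol centre and the unquaternised amine being untouched.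

Step 3
Reactants: 6 (2S,3E)-5-[benzyl(methyl)amino]pent-3-en-2-ol; 7 propanoyl chloride
Product: 8 (2S,3E)-5-[benzyl(methyl)amino]pent-3-en-2-yl propanoate
Conditions: Et3N, DMAP (cat.), CH2Cl2, 0 °C
Reagents that add atoms: none
Why: Nucleophilic acyl substitution (DMAP-catalysed O-acylation) of the secondary allylic alcohol; the tertiary amine cannot be acylated and the stereocentre is not touched.

Step 4
Reactants: 8 (2S,3E)-5-[benzyl(methyl)amino]pent-3-en-2-yl propanoate
Product: 12 (2S,3R,4E)-3-{[benzyl(methyl)amino]methyl}-2-methylhex-4-enoic acid, via lithium enolate 9 (not isolated), via silyl ketene acetal 10 (not isolated), via trimethylsilyl ester 11 (not isolated)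
Conditions: LiN(i-Pr)2, THF/DMPU, −78 °C; Me3SiCl, −78 °C to 50 °C; aq. NaOH, then pH 7
Reagents that add atoms: none
Why: Ireland–Claisen rearrangement: enolisation in the presence of DMPU gives the (Z)-silyl ketene acetal (methyl cis to OSiMe3), and the chair transition state with the carbinol methyl group equatorial transfers the S carbinol centre to C7a (3R), sets C7 (2S) and forms the (E)-propenyl group, a minor C7 epimer from the other ketene acetal geometry being harmless because C7 is equilibrated in step 10.

Step 5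
Reactants: 12 (2S,3R,4E)-3-{[benzyl(methyl)amino]methyl}-2-methylhex-4-enoic acid
Product: 14 (2S,3R,4E)-3-{[benzyl(methyl)amino]methyl}-N-methoxy-N,2-dimethylhex-4-enamide, via acyl imidazolide 13 (not isolated)
Conditions: 1,1'-carbonyldiimidazole, CH2Cl2/DMF, rt; then MeNHOMe·HCl, rt
Reagents that add atoms: N,O-dimethylhydroxylamine hydrochloride, CNOC.Cl
Why: Weinreb amide formation through the acyl imidazolide, a mild activation without added base that should keep the α-stereocentre intact.

Step 6
Reactants: 14 (2S,3R,4E)-3-{[benzyl(methyl)amino]methyl}-N-methoxy-N,2-dimethylhex-4-enamide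
Product: 17 (2S,3R,4E)-3-{[(tert-butoxycarbonyl)(methyl)amino]methyl}-N-methoxy-N,2-dimethylhex-4-enamide, via chloroethyl carbamate 15 (not isolated), via amine hydrochloride 16 (not isolated)
Conditions: ClCO2CH(Cl)CH3, ClCH2CH2Cl, 0 °C to 80 °C; evaporate; MeOH, 65 °C; evaporate; Boc2O, Et3N, CH2Cl2, 0 °C to rt
Reagents that add atoms: di-tert-butyl dicarbonate, CC(C)(C)OC(=O)OC(=O)OC(C)(C)C
Why: Chloroformate N-dealkylation (von Braun type): the acylammonium ion loses benzyl to chloride in preference to methyl or the primary alkyl group, methanolysis of the 1-chloroethyl carbamate frees the amine as its hydrochloride, and this is trapped as the Boc carbamate before it can lactamise onto the amide.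

Step 7
Reactants: 17 (2S,3R,4E)-3-{[(tert-butoxycarbonyl)(methyl)amino]methyl}-N-methoxy-N,2-dimethylhex-4-enamide
Product: 19 tert-butyl methyl[(2R,3S)-3-methyl-4-oxo-2-[(E)-prop-1-enyl]hex-5-yn-1-yl]carbamate, via magnesium hemiaminal 18 (not isolated)
Conditions: HC≡CMgBr, THF, 0 °C to rt; then cold 1 M aq. HCl
Reagents that add atoms: ethynylmagnesium bromide, C#C[Mg]Br
Why: Weinreb ketone synthesis: the chelated magnesium hemiaminal resists a second addition and collapses to the ynone only on the cold acidic quench, which also keeps the liberated hydroxylamine protonated so that it does not add to the ynone.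

Step 8
Reactants: 19 tert-butyl methyl[(2R,3S)-3-methyl-4-oxo-2-[(E)-prop-1-enyl]hex-5-yn-1-yl]carbamate
Product: 21 (5S,6R)-1,5-dimethyl-6-[(E)-prop-1-enyl]-1,5,6,7-tetrahydro-4H-azepin-4-one, via chlorovinyl ketone 20 (not isolated)
Conditions: HCl (4 M in dioxane), 0 °C to rt; evaporate; K2CO3, MeOH (0.02 M), rt
Reagents that add atoms: none
Why: Amino-ynone cyclisation to a cyclic enaminone: HCl removes the Boc group and adds across the ynone to a β-chlorovinyl ketone, and on neutralisation the methylamino group closes the seven-membered ring at C3 by conjugate addition–elimination (formal 7-endo addition), the conjugated vinylogous amide being the thermodynamic sink.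

Step 9
Reactants: 21 (5S,6R)-1,5-dimethyl-6-[(E)-prop-1-enyl]-1,5,6,7-tetrahydro-4H-azepin-4-one
Product: 24 (4aR,7S,7aR)-2,4,7-trimethyl-1,2,4a,5,7,7a-hexahydro-6H-cyclopenta[c]pyridin-6-one, via cyclobutane photoadduct 22 (not isolated), via iminium enolate 23 (not isolated)
Conditions: hν (350 nm lamps, Pyrex vessel), degassed MeCN (0.005 M), rt; evaporate below 30 °C and use crude
Reagents that add atoms: none
Why: Proposed new method: excitation of the vinylogous amide N2–C3=C5–C6=O (triplet after intersystem crossing) should lead its electrophilic α-carbon C5 to add to the proximal propenyl carbon C4a in a 5-exo (1,5) closure that forms the cyclopentanone ring C4a–C5–C6–C7–C7a, and the resulting 1,4-biradical (aminoalkyl radical at C3, secondary radical at C4) should recombine to the C3–C4 bond, which closes the six-membered ring N2–C3–C4–C4a–C7a–C1 and the transient cyclobutane of 22; the N2 lone pair then expels the C3–C5 bond (retro-Mannich fragmentation, driven by cyclobutane strain and the enolate leaving group) to give zwitterion 23, and proton transfer from C4 to C5 leaves the C6 ketone and the C3=C4 enamine. The closest known reaction type is the intramolecular [2+2] photocycloaddition of acyclic and six-membered vinylogous amides to tethered alkenes with retro-Mannich fragmentation of the aminocyclobutane; new here are the seven-membered chromophore and the attachment of the alkene to the ring carbon (C7a) opposite the C3=C5 bond. The only stereocentre created, C4a, is controlled by C7a, because the propenyl group can reach C5 and C3 only across its own face of the azepinone and the C1–N2–C3 strap then holds C1 and C4 cis on the cyclopentane; C4 ends trigonal, so alkene isomerisation and biradical rotation cost nothing, and C7 is carried through. The step needs regioselectivity between two five-membered first closures, C5 to C4a (wanted) and C3 to C4a (through N2 and C1, which would end in a pyrrolidine-fused cyclohexanone), and chemoselectivity against dimerisation; the first should be secured by polarity (the acyl-substituted C5 terminus is the electrophilic one and the alkene is electron-rich, whereas C3 is a stabilised, nucleophilic aminoalkyl centre) and by the cis C7 methyl group, which keeps the propenyl group pseudo-axial over the chromophore and disfavours the rotamer with C4 over C5, the second by high dilution. Fragmentation is unambiguous because only the C3–C5 bond lies between the nitrogen donor and the carbonyl acceptor.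

Step 10
Reactants: 24 (4aR,7S,7aR)-2,4,7-trimethyl-1,2,4a,5,7,7a-hexahydro-6H-cyclopenta[c]pyridin-6-one
Product: 25 (4R,4aS,7S,7aR)-2,4,7-trimethyloctahydro-6H-cyclopenta[c]pyridin-6-one
Conditions: H2 (1 atm), 10% Pd/C, EtOAc, rt; filter; K2CO3, MeOH, rt
Reagents that add atoms: none
Why: Heterogeneous hydrogenation of the enamine: the C4a–C5 bond is pseudo-axial (it avoids the C4 methyl group) and shields the concave face, so H2 should add to C3=C4 from the convex face (that of H4a and H7a) and set C4 (R), after which carbonate equilibrates the only enolisable stereocentre, C7, to the epimer with the methyl group trans to C1 (7S), so that any C7 epimer carried from step 4 converges.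

Step 11
Reactants: 25 (4R,4aS,7S,7aR)-2,4,7-trimethyloctahydro-6H-cyclopenta[c]pyridin-6-one
Product: 26 (4R,4aS,6S,7S,7aR)-2,4,7-trimethyloctahydro-1H-cyclopenta[c]pyridin-6-ol
Conditions: NaBH4, MeOH, −20 °C to 0 °C
Reagents that add atoms: none
Why: Hydride reduction of the cyclopentanone: the piperidine ring covers the concave face, so borohydride should attack C6 from the convex face and give the 6S alcohol (hydroxyl cis to the piperidine ring, trans to the C7 methyl group), the C6 epimer of the alcohol unit of the target.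

Step 12
Reactants: 27 ferulic acid
Product: 28 (E)-3-{3-methoxy-4-[(4-methylphenyl)sulfonyloxy]phenyl}prop-2-enoic acid
Conditions: TsCl, NaOH, H2O/THF, 0 °C to rt; then aq. HCl to pH 2
Reagents that add atoms: 4-methylbenzenesulfonyl chloride, Cc1ccc(cc1)S(Cl)(=O)=O
Why: Schotten–Baumann sulfonylation: the phenoxide is tosylated in aqueous base, while any mixed anhydride formed at the carboxylate is hydrolysed back.

Step 13
Reactants: 28 (E)-3-{3-methoxy-4-[(4-methylphenyl)sulfonyloxy]phenyl}prop-2-enoic acid (two molecules)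
Product: 29 (1α,2α,3β,4β)-2,4-bis{3-methoxy-4-[(4-methylphenyl)sulfonyloxy]phenyl}cyclobutane-1,3-dicarboxylic acid
Conditions: hν (high-pressure Hg lamp, Pyrex), powdered crystals suspended in water, rt
Reagents that add atoms: none
Why: Topochemical [2+2] photodimerisation of a cinnamic acid: in head-to-tail crystal packing, neighbours related by an inversion centre dimerise to the α-truxillic acid, so the lattice sets all four cyclobutane stereocentres in the centrosymmetric, achiral diacid.

Step 14
Reactants: 26 (4R,4aS,6S,7S,7aR)-2,4,7-trimethyloctahydro-1H-cyclopenta[c]pyridin-6-ol (2.2 equivalents); 29 (1α,2α,3β,4β)-2,4-bis{3-methoxy-4-[(4-methylphenyl)sulfonyloxy]phenyl}cyclobutane-1,3-dicarboxylic acid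
Product: 30 bis[(4R,4aS,6R,7S,7aR)-2,4,7-trimethyloctahydro-1H-cyclopenta[c]pyridin-6-yl] (1α,2α,3β,4β)-2,4-bis{3-methoxy-4-[(4-methylphenyl)sulfonyloxy]phenyl}cyclobutane-1,3-dicarboxylate
Conditions: PPh3, i-PrO2C–N=N–CO2i-Pr (DIAD), THF, 0 °C to rt
Reagents that add atoms: none
Why: Double Mitsunobu esterification: each alcohol is activated by PPh3/DIAD and displaced by a carboxylate of 29 in an SN2 reaction with inversion, which sets both C6 centres to R, while the tertiary amines and the aryl sulfonates are inert.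

Step 15
Reactants: 30 bis[(4R,4aS,6R,7S,7aR)-2,4,7-trimethyloctahydro-1H-cyclopenta[c]pyridin-6-yl] (1α,2α,3β,4β)-2,4-bis{3-methoxy-4-[(4-methylphenyl)sulfonyloxy]phenyl}cyclobutane-1,3-dicarboxylate
Product: 31 bis[(4R,4aS,6R,7S,7aR)-2,4,7-trimethyloctahydro-1H-cyclopenta[c]pyridin-6-yl] (1α,2α,3β,4β)-2,4-bis(4-hydroxy-3-methoxyphenyl)cyclobutane-1,3-dicarboxylate (CNP0283097.2)
Conditions: Na/Hg, Na2HPO4, MeOH/THF, −20 °C to 0 °C
Reagents that add atoms: none
Why: Reductive S–O cleavage of the aryl sulfonates by electron transfer from sodium amalgam under phosphate buffering should free both phenols without touching the secondary alkyl esters or epimerising the cyclobutane.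

Compound list
1 | (S)-but-3-yn-2-ol | C#C[C@H](C)O | starting material
2 | N-methylbenzylamine | CNCc1ccccc1 | starting material
3 | N-benzyl-N-methylmethaniminium ion | C=[N+](C)Cc1ccccc1 | intermediate (not isolated)
4 | (2S)-5-[benzyl(methyl)amino]pent-3-yn-2-ol | C[C@H](O)C#CCN(C)Cc1ccccc1 | intermediate
5 | lithium (5S)-3-{[benzyl(methyl)amino]methyl}-5-methyl-2,5-dihydro-1,2-oxaaluminol-2-uide (cyclic alkenylaluminate) | C[C@H]1C=C(CN(C)Cc2ccccc2)[AlH2-]O1.[Li+] | intermediate (not isolated)
6 | (2S,3E)-5-[benzyl(methyl)amino]pent-3-en-2-ol | C[C@H](O)/C=C/CN(C)Cc1ccccc1 | intermediate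
7 | propanoyl chloride | CCC(Cl)=O | starting material
8 | (2S,3E)-5-[benzyl(methyl)amino]pent-3-en-2-yl propanoate | CCC(=O)O[C@@H](C)/C=C/CN(C)Cc1ccccc1 | intermediate
9 | lithium enolate of 8, methyl group cis to O–Li | C/C=C(\[O-])O[C@@H](C)/C=C/CN(C)Cc1ccccc1.[Li+] | intermediate (not isolated)
10 | (Z)-trimethylsilyl ketene acetal of 8, methyl group cis to OSiMe3 | C/C=C(\O[Si](C)(C)C)O[C@@H](C)/C=C/CN(C)Cc1ccccc1 | intermediate (not isolated)
11 | trimethylsilyl (2S,3R,4E)-3-{[benzyl(methyl)amino]methyl}-2-methylhex-4-enoate | C[Si](C)(C)OC(=O)[C@@H](C)[C@@H](/C=C/C)CN(C)Cc1ccccc1 | intermediate (not isolated)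
12 | (2S,3R,4E)-3-{[benzyl(methyl)amino]methyl}-2-methylhex-4-enoic acid | OC(=O)[C@@H](C)[C@@H](/C=C/C)CN(C)Cc1ccccc1 | intermediate
13 | (2S,3R,4E)-3-{[benzyl(methyl)amino]methyl}-1-(imidazol-1-yl)-2-methylhex-4-en-1-one (acyl imidazolide) | O=C(n1ccnc1)[C@@H](C)[C@@H](/C=C/C)CN(C)Cc1ccccc1 | intermediate (not isolated)
14 | (2S,3R,4E)-3-{[benzyl(methyl)amino]methyl}-N-methoxy-N,2-dimethylhex-4-enamide | CON(C)C(=O)[C@@H](C)[C@@H](/C=C/C)CN(C)Cc1ccccc1 | intermediate
15 | (2S,3R,4E)-3-({[(1-chloroethoxy)carbonyl](methyl)amino}methyl)-N-methoxy-N,2-dimethylhex-4-enamide (chloroethyl centre not defined) | CON(C)C(=O)[C@@H](C)[C@@H](/C=C/C)CN(C)C(=O)OC(C)Cl | intermediate (not isolated)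
16 | (2S,3R,4E)-N-methoxy-N,2-dimethyl-3-[(methylamino)methyl]hex-4-enamide hydrochloride | CON(C)C(=O)[C@@H](C)[C@@H](/C=C/C)CNC.Cl | intermediate (not isolated)
17 | (2S,3R,4E)-3-{[(tert-butoxycarbonyl)(methyl)amino]methyl}-N-methoxy-N,2-dimethylhex-4-enamide | CON(C)C(=O)[C@@H](C)[C@@H](/C=C/C)CN(C)C(=O)OC(C)(C)C | intermediate
18 | bromomagnesium N-methoxy-N-methyl hemiaminal from 17 and the acetylide (hemiaminal carbon not defined) | C#CC(O[Mg]Br)(N(C)OC)[C@@H](C)[C@@H](/C=C/C)CN(C)C(=O)OC(C)(C)C | intermediate (not isolated)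
19 | tert-butyl methyl[(2R,3S)-3-methyl-4-oxo-2-[(E)-prop-1-enyl]hex-5-yn-1-yl]carbamate | C#CC(=O)[C@@H](C)[C@@H](/C=C/C)CN(C)C(=O)OC(C)(C)C | intermediate
20 | (4S,5R,6E)-1-chloro-4-methyl-5-[(methylamino)methyl]octa-1,6-dien-3-one hydrochloride (C1=C2 geometry not defined) | ClC=CC(=O)[C@@H](C)[C@@H](/C=C/C)CNC.Cl | intermediate (not isolated)
21 | (5S,6R)-1,5-dimethyl-6-[(E)-prop-1-enyl]-1,5,6,7-tetrahydro-4H-azepin-4-one | CN1C=CC(=O)[C@@H](C)[C@@H](/C=C/C)C1 | intermediate
22 | 2,4,7-trimethyl-4-azatricyclo[4.3.0.0(3,9)]nonan-8-one, the aminocyclobutane photoadduct (cage built on the propenyl face; methyl-bearing cyclobutane carbon, alkaloid C4, not defined) | CN1C[C@H]2[C@H](C)C(=O)[C@H]3[C@@H]1C(C)[C@@H]23 | intermediate (not isolated)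
23 | iminium enolate zwitterion (N2=C3 iminium, C5=C6–O− enolate; C4a, C7 and C7a as in 24, C4 not defined) | C[N+]1=CC(C)[C@@H]2C=C([O-])[C@@H](C)[C@@H]2C1 | intermediate (not isolated)
24 | (4aR,7S,7aR)-2,4,7-trimethyl-1,2,4a,5,7,7a-hexahydro-6H-cyclopenta[c]pyridin-6-one | O=C1C[C@@H]2[C@@H](CN(C)C=C2C)[C@@H]1C | intermediate
25 | (4R,4aS,7S,7aR)-2,4,7-trimethyloctahydro-6H-cyclopenta[c]pyridin-6-one | O=C1C[C@@H]2[C@@H](CN(C)C[C@@H]2C)[C@@H]1C | intermediate
26 | (4R,4aS,6S,7S,7aR)-2,4,7-trimethyloctahydro-1H-cyclopenta[c]pyridin-6-ol | O[C@H]1C[C@@H]2[C@@H](CN(C)C[C@@H]2C)[C@@H]1C | intermediate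
27 | ferulic acid | COc1cc(/C=C/C(=O)O)ccc1O | starting material
28 | (E)-3-{3-methoxy-4-[(4-methylphenyl)sulfonyloxy]phenyl}prop-2-enoic acid | COc1cc(/C=C/C(=O)O)ccc1OS(=O)(=O)c1ccc(C)cc1 | intermediate
29 | (1α,2α,3β,4β)-2,4-bis{3-methoxy-4-[(4-methylphenyl)sulfonyloxy]phenyl}cyclobutane-1,3-dicarboxylic acid | COc1cc([C@H]2[C@H](C(=O)O)[C@H](c3ccc(OS(=O)(=O)c4ccc(C)cc4)c(OC)c3)[C@H]2C(=O)O)ccc1OS(=O)(=O)c1ccc(C)cc1 | intermediate
30 | bis[(4R,4aS,6R,7S,7aR)-2,4,7-trimethyloctahydro-1H-cyclopenta[c]pyridin-6-yl] (1α,2α,3β,4β)-2,4-bis{3-methoxy-4-[(4-methylphenyl)sulfonyloxy]phenyl}cyclobutane-1,3-dicarboxylate | COc1cc([C@H]2[C@H](C(=O)O[C@@H]3C[C@@H]4[C@@H](CN(C)C[C@@H]4C)[C@@H]3C)[C@H](c3ccc(OS(=O)(=O)c4ccc(C)cc4)c(OC)c3)[C@H]2C(=O)O[C@@H]2C[C@@H]3[C@@H](CN(C)C[C@@H]3C)[C@@H]2C)ccc1OS(=O)(=O)c1ccc(C)cc1 | intermediate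
31 | bis[(4R,4aS,6R,7S,7aR)-2,4,7-trimethyloctahydro-1H-cyclopenta[c]pyridin-6-yl] (1α,2α,3β,4β)-2,4-bis(4-hydroxy-3-methoxyphenyl)cyclobutane-1,3-dicarboxylate (CNP0283097.2) | COc1cc([C@H]2[C@H](C(=O)O[C@@H]3C[C@@H]4[C@@H](CN(C)C[C@@H]4C)[C@@H]3C)[C@H](c3ccc(O)c(OC)c3)[C@H]2C(=O)O[C@@H]2C[C@@H]3[C@@H](CN(C)C[C@@H]3C)[C@@H]2C)ccc1O | target

Total step count: 15.
Longest linear sequence: 13 steps (steps 1 to 11, then 14 and 15); steps 12 and 13 are the two-step diacid branch.

Steps most likely to fail

Step 9. The excited seven-membered chromophore may decay by twisting about C3=C5 without bonding, the first bond may form from C3 instead of C5 (wrong regiochemistry), or intermolecular dimerisation may compete. The fallback uses known chemistry, sets out from 17 and returns at 25. Vinylmagnesium bromide would convert the Weinreb amide into the dienone tert-butyl methyl[(2R,3S)-3-methyl-4-oxo-2-[(E)-prop-1-enyl]hex-5-en-1-yl]carbamate F1. Ring-closing metathesis with the second-generation Grubbs catalyst (CH2Cl2, 40 °C), with loss of propene, would give the cyclopentenone tert-butyl methyl{[(1R,5S)-5-methyl-4-oxocyclopent-2-en-1-yl]methyl}carbamate F2. CF3CO2H would remove the Boc group to give (4R,5S)-5-methyl-4-[(methylamino)methyl]cyclopent-2-en-1-one trifluoroacetate F3, and N-alkylation with 2,3-dibromopropene (i-Pr2NEt, MeCN) would give (4R,5S)-4-{[(2-bromoprop-2-enyl)(methyl)amino]methyl}-5-methylcyclopent-2-en-1-one F4. Bu3SnH/AIBN (benzene, 80 °C) would generate the vinyl radical at C4, which closes 6-exo-trig onto the enone β-carbon C4a from the face of its own tether (cis fusion) to give (4aR,7S,7aR)-2,7-dimethyl-4-methylideneoctahydro-6H-cyclopenta[c]pyridin-6-one F5. Hydrogenation of the exocyclic alkene from the convex face (H2, Pd/C), followed by the carbonate equilibration of step 10, would give 25.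

Step 8. Ring closure may stall at the five-membered carbinolamine formed by addition of the amine to the ketone carbonyl, or the chlorovinyl ketone may oligomerise before the seven-membered ring closes. The fallback sets out from 17 and returns at 21. MeMgBr would give the methyl ketone tert-butyl methyl[(2R,3S)-3-methyl-4-oxo-2-[(E)-prop-1-enyl]pentyl]carbamate F6. Condensation at the methyl group with tert-butoxybis(dimethylamino)methane (toluene, 80 °C) would give the enaminone tert-butyl [(2R,3S,5E)-6-(dimethylamino)-3-methyl-4-oxo-2-[(E)-prop-1-enyl]hex-5-enyl](methyl)carbamate F7. CF3CO2H would remove the Boc group to give (1E,4S,5R,6E)-1-(dimethylamino)-4-methyl-5-[(methylamino)methyl]octa-1,6-dien-3-one trifluoroacetate F8, and warming with K2CO3 in MeOH would close the ring at C3 by amine exchange with loss of dimethylamine, giving 21. The enaminone carbonyl is a poor electrophile, so carbonyl addition is suppressed in this variant.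

Step 14. The second esterification may be slow on the hindered monoester, and the activated alcohol may eliminate or be captured by the hydrazide instead of the carboxylate. The fallback separates inversion from ester formation, sets out from 26 and 29 and returns at 30. A Mitsunobu reaction of 26 with the more acidic, unhindered 4-nitrobenzoic acid would give (4R,4aS,6R,7S,7aR)-2,4,7-trimethyloctahydro-1H-cyclopenta[c]pyridin-6-yl 4-nitrobenzoate F9. Methanolysis (K2CO3, MeOH) would give the 6R alcohol (4R,4aS,6R,7S,7aR)-2,4,7-trimethyloctahydro-1H-cyclopenta[c]pyridin-6-ol F10. Diacid 29 would be converted with (COCl)2 and catalytic DMF into (1α,2α,3β,4β)-2,4-bis{3-methoxy-4-[(4-methylphenyl)sulfonyloxy]phenyl}cyclobutane-1,3-dicarbonyl dichloride F11, which would acylate two equivalents of the 6R alcohol (Et3N, DMAP, CH2Cl2) with retention to give 30.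

Further compounds
F1 | step 9 | tert-butyl methyl[(2R,3S)-3-methyl-4-oxo-2-[(E)-prop-1-enyl]hex-5-en-1-yl]carbamate | C=CC(=O)[C@@H](C)[C@@H](/C=C/C)CN(C)C(=O)OC(C)(C)C
F2 | step 9 | tert-butyl methyl{[(1R,5S)-5-methyl-4-oxocyclopent-2-en-1-yl]methyl}carbamate | O=C1C=C[C@@H](CN(C)C(=O)OC(C)(C)C)[C@@H]1C
F3 | step 9 | (4R,5S)-5-methyl-4-[(methylamino)methyl]cyclopent-2-en-1-one trifluoroacetate | O=C1C=C[C@@H](CNC)[C@@H]1C.OC(=O)C(F)(F)F
F4 | step 9 | (4R,5S)-4-{[(2-bromoprop-2-enyl)(methyl)amino]methyl}-5-methylcyclopent-2-en-1-one | O=C1C=C[C@@H](CN(C)CC(Br)=C)[C@@H]1C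
F5 | step 9 | (4aR,7S,7aR)-2,7-dimethyl-4-methylideneoctahydro-6H-cyclopenta[c]pyridin-6-one | O=C1C[C@@H]2[C@@H](CN(C)CC2=C)[C@@H]1C
F6 | step 8 | tert-butyl methyl[(2R,3S)-3-methyl-4-oxo-2-[(E)-prop-1-enyl]pentyl]carbamate | CC(=O)[C@@H](C)[C@@H](/C=C/C)CN(C)C(=O)OC(C)(C)C
F7 | step 8 | tert-butyl [(2R,3S,5E)-6-(dimethylamino)-3-methyl-4-oxo-2-[(E)-prop-1-enyl]hex-5-enyl](methyl)carbamate | CN(C)/C=C/C(=O)[C@@H](C)[C@@H](/C=C/C)CN(C)C(=O)OC(C)(C)C
F8 | step 8 | (1E,4S,5R,6E)-1-(dimethylamino)-4-methyl-5-[(methylamino)methyl]octa-1,6-dien-3-one trifluoroacetate | CN(C)/C=C/C(=O)[C@@H](C)[C@@H](/C=C/C)CNC.OC(=O)C(F)(F)F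
F9 | step 14 | (4R,4aS,6R,7S,7aR)-2,4,7-trimethyloctahydro-1H-cyclopenta[c]pyridin-6-yl 4-nitrobenzoate | O=C(O[C@@H]1C[C@@H]2[C@@H](CN(C)C[C@@H]2C)[C@@H]1C)c1ccc(cc1)[N+](=O)[O-]
F10 | step 14 | (4R,4aS,6R,7S,7aR)-2,4,7-trimethyloctahydro-1H-cyclopenta[c]pyridin-6-ol | O[C@@H]1C[C@@H]2[C@@H](CN(C)C[C@@H]2C)[C@@H]1C
F11 | step 14 | (1α,2α,3β,4β)-2,4-bis{3-methoxy-4-[(4-methylphenyl)sulfonyloxy]phenyl}cyclobutane-1,3-dicarbonyl dichloride | COc1cc([C@H]2[C@H](C(Cl)=O)[C@H](c3ccc(OS(=O)(=O)c4ccc(C)cc4)c(OC)c3)[C@H]2C(Cl)=O)ccc1OS(=O)(=O)c1ccc(C)cc1
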